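**Assumption:** the target has no stereocentre and no stereogenic double bond (it is achiral), so the "single enantiomer" is the compound itself and no stereocontrol is needed.

## Retrosynthetic overview

1. The ArCH2–C(=O)Ar' ketone comes from regioselective Markovnikov hydration of the diarylalkyne 6; the p-anisyl ring directs C=O onto its own carbon.
2. Alkyne 6 comes from Sonogashira coupling of aryl triflate 4 with 4-ethynylanisole 5.
3. Triflate 4 comes from para-selective O-triflation of acylphloroglucinol 3, whose two ortho OH groups are hydrogen-bonded to the ketone.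
4. Compound 3 comes from Friedel–Crafts acylation of phloroglucinol 1 with 4-methylpentanoyl chloride 2.
5. No ring is formed: both benzene rings are bought (1 and 5), and there are no stereocentres.

## Route

Step 1
Reactants: 1 phloroglucinol; 2 4-methylpentanoyl chloride
Product: 3 4-methyl-1-(2,4,6-trihydroxyphenyl)pentan-1-one
Conditions: AlCl3 (4 equiv), CH2Cl2/PhNO2, 0 °C → 40 °C; then ice/aq. HCl
Reagents that add atoms: none
Why: Friedel–Crafts C-acylation of C3-symmetric phloroglucinol has no regiochemical issue, and the first acyl group (held as its aluminium chelate) deactivates the ring against a second acylation.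

Step 2
Reactants: 3 4-methyl-1-(2,4,6-trihydroxyphenyl)pentan-1-one
Product: 4 3,5-dihydroxy-4-(4-methylpentanoyl)phenyl trifluoromethanesulfonate
Conditions: PhNTf2 (1.0 equiv), i-Pr2NEt (1.1 equiv), THF, 0 °C → rt; dilute HCl wash
Reagents that add atoms: N-phenyl-bis(trifluoromethanesulfonimide) (PhNTf2), O=S(=O)(N(c1ccccc1)S(=O)(=O)C(F)(F)F)C(F)(F)F
Why: Chemoselective O-triflation: the 4-OH is the most acidic and the only OH not hydrogen-bonded to the ketone, so the mild triflyl donor should react there first, and 1.0 equiv limits over-triflation.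

Step 3
Reactants: 4 3,5-dihydroxy-4-(4-methylpentanoyl)phenyl trifluoromethanesulfonate; 5 4-ethynylanisole
Product: 6 1-{2,6-dihydroxy-4-[(4-methoxyphenyl)ethynyl]phenyl}-4-methylpentan-1-one
Conditions: PdCl2(PPh3)2 (5 mol %), CuI (10 mol %), Et3N (4 equiv), DMF, 60 °C, degassed (Ar)
Reagents that add atoms: none
Why: Sonogashira coupling at an unhindered C–OTf bond that is activated by the para ketone; free phenols and the ketone tolerate the amine base.

Step 4
Reactants: 6 1-{2,6-dihydroxy-4-[(4-methoxyphenyl)ethynyl]phenyl}-4-methylpentan-1-one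
Product: 8 1-{2,6-dihydroxy-4-[2-(4-methoxyphenyl)-2-oxoethyl]phenyl}-4-methylpentan-1-one (target CNP0142242.0), via enol tautomer 7 (not isolated)
Conditions: p-TsOH·H2O (1.5 equiv), EtOH/H2O (10:1), 80 °C
Reagents that add atoms: water, O
Why: Acid-mediated Markovnikov alkyne hydration: protonation gives the vinyl cation stabilised by the p-anisyl ring (the other ring is electron-poor through its para acyl group), so water adds at the anisyl-bearing carbon and the enol tautomerises to the ketone. The OH groups are meta to the alkyne, so no benzofuran can form; no stereocentre is created and the addition sets nothing free.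

## Compound list

1 | phloroglucinol (benzene-1,3,5-triol) | Oc1cc(O)cc(O)c1 | starting material
2 | 4-methylpentanoyl chloride | CC(C)CCC(=O)Cl | starting material
3 | 4-methyl-1-(2,4,6-trihydroxyphenyl)pentan-1-one | CC(C)CCC(=O)c1c(O)cc(O)cc1O | intermediate
4 | 3,5-dihydroxy-4-(4-methylpentanoyl)phenyl trifluoromethanesulfonate | CC(C)CCC(=O)c1c(O)cc(OS(=O)(=O)C(F)(F)F)cc1O | intermediate
5 | 4-ethynylanisole (1-ethynyl-4-methoxybenzene) | COc1ccc(C#C)cc1 | starting material
6 | 1-{2,6-dihydroxy-4-[(4-methoxyphenyl)ethynyl]phenyl}-4-methylpentan-1-one | COc1ccc(C#Cc2cc(O)c(C(=O)CCC(C)C)c(O)c2)cc1 | intermediate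
7 | 1-{2,6-dihydroxy-4-[(Z)-2-hydroxy-2-(4-methoxyphenyl)ethenyl]phenyl}-4-methylpentan-1-one (enol tautomer, not isolated; drawn as Z, the geometry is lost on tautomerisation) | COc1ccc(/C(O)=C/c2cc(O)c(C(=O)CCC(C)C)c(O)c2)cc1 | intermediate
8 | 1-{2,6-dihydroxy-4-[2-(4-methoxyphenyl)-2-oxoethyl]phenyl}-4-methylpentan-1-one | COc1ccc(C(=O)Cc2cc(O)c(C(=O)CCC(C)C)c(O)c2)cc1 | target

## Summary

Total step count: 4.
Longest linear sequence: 4 steps (1 → 3 → 4 → 6 → 8).

**Steps most likely to fail, with fallbacks**

**Step 2 (selective mono-triflation).** The risk is a mixture of 4-triflate, ortho-triflate and bis-triflates. The fallback sets the substitution pattern by directed ortho-metalation instead of differentiating three OH groups. It sets out from 5 (and uses 2) and comes back to the route at 6. Commercial 5-bromoresorcinol is protected with MOMCl/i-Pr2NEt in CH2Cl2 to give 1-bromo-3,5-bis(methoxymethoxy)benzene F1. Sonogashira coupling of this bromide with 5 (PdCl2(PPh3)2, CuI, Et3N, 70 °C) gives 1-{[3,5-bis(methoxymethoxy)phenyl]ethynyl}-4-methoxybenzene F2. n-BuLi in THF (−20 → 0 °C) deprotonates only the position flanked by both OMOM groups, giving {4-[(4-methoxyphenyl)ethynyl]-2,6-bis(methoxymethoxy)phenyl}lithium F3. This is quenched with N-methoxy-N,4-dimethylpentanamide F4 (made from 2 with MeNHOMe·HCl and Et3N in CH2Cl2) to give 1-{4-[(4-methoxyphenyl)ethynyl]-2,6-bis(methoxymethoxy)phenyl}-4-methylpentan-1-one F5. Finally 2 M HCl in MeOH at 40 °C removes both MOM groups and delivers 6.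

**Step 3 (Sonogashira on the free bis-phenol triflate).** The chelating 2,6-dihydroxyaryl ketone can sequester copper and the phenoxide-rich triflate may react slowly, so that 5 homocouples instead. The fallback is a copper-free Suzuki–Miyaura alkynylation with a preformed boron nucleophile. It sets out from 5 and comes back at 6. Compound 5 is deprotonated (n-BuLi, THF, −78 °C), borylated with B(OMe)3 and treated with aqueous KHF2 to give potassium trifluoro[(4-methoxyphenyl)ethynyl]borate F6. This salt is coupled with 4 (PdCl2(dppf), Cs2CO3, THF/H2O, 70 °C) to give 6.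

**Step 4 (alkyne hydration).** The risks are incomplete conversion, some regioisomeric ketone, or acid-promoted degradation of the acylresorcinol. The fallback brings in the carbonyl already in place by Pd-catalysed ketone α-arylation, with no alkyne at all. It sets out from 4 and comes back at 8. Compound 4 is protected with MOMCl/i-Pr2NEt in CH2Cl2 to give 3,5-bis(methoxymethoxy)-4-(4-methylpentanoyl)phenyl trifluoromethanesulfonate F7. Buchwald–Hartwig α-arylation of commercial 4'-methoxyacetophenone (2 equiv) with this triflate (Pd2(dba)3, XPhos, K3PO4, toluene, 90 °C) gives 1-{4-[2-(4-methoxyphenyl)-2-oxoethyl]-2,6-bis(methoxymethoxy)phenyl}-4-methylpentan-1-one F8. The unhindered methyl-ketone enolate should out-compete the enolate of the twisted, di-ortho-substituted ketone. 2 M HCl in MeOH at 40 °C then removes the MOM groups to give 8.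

## Further compounds

F1 | step 2 | 1-bromo-3,5-bis(methoxymethoxy)benzene | COCOc1cc(Br)cc(OCOC)c1
F2 | step 2 | 1-{[3,5-bis(methoxymethoxy)phenyl]ethynyl}-4-methoxybenzene | COCOc1cc(C#Cc2ccc(OC)cc2)cc(OCOC)c1
F3 | step 2 | {4-[(4-methoxyphenyl)ethynyl]-2,6-bis(methoxymethoxy)phenyl}lithium | [Li]c1c(OCOC)cc(C#Cc2ccc(OC)cc2)cc1OCOC
F4 | step 2 | N-methoxy-N,4-dimethylpentanamide | CON(C)C(=O)CCC(C)C
F5 | step 2 | 1-{4-[(4-methoxyphenyl)ethynyl]-2,6-bis(methoxymethoxy)phenyl}-4-methylpentan-1-one | COCOc1cc(C#Cc2ccc(OC)cc2)cc(OCOC)c1C(=O)CCC(C)C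
F6 | step 3 | potassium trifluoro[(4-methoxyphenyl)ethynyl]borate | [K+].F[B-](F)(F)C#Cc1ccc(OC)cc1
F7 | step 4 | 3,5-bis(methoxymethoxy)-4-(4-methylpentanoyl)phenyl trifluoromethanesulfonate | COCOc1cc(OS(=O)(=O)C(F)(F)F)cc(OCOC)c1C(=O)CCC(C)C
F8 | step 4 | 1-{4-[2-(4-methoxyphenyl)-2-oxoethyl]-2,6-bis(methoxymethoxy)phenyl}-4-methylpentan-1-one | COCOc1cc(CC(=O)c2ccc(OC)cc2)cc(OCOC)c1C(=O)CCC(C)C
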